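The ten-membered ring is disconnected at C7–C8. In that ring the C4 tertiary allylic alcohol, the E-C5=C6 alkene and the C7 isopropyl stereocentre form a 1,4 oxygen/carbon pattern across an alkene. This is the imprint of a nucleophile adding to the far end of a π-allyl unit released from a C4–C5 epoxide attached to a C6=C7 alkene. One palladium-catalysed step on an acyclic nitro vinyl epoxide therefore closes the ring, unveils the C4 carbinol, sets the 5E alkene and relays the epoxide configuration to C7; the nitro group that activates C8 is later exchanged for the C8 oxygen. The precursor is a (4R,5S)-cis-epoxide from Sharpless epoxidation of a nerol unit, bearing an (E)-3-methylbutenyl group and a nitroethyl-terminated E-trisubstituted alkene.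

Key step: step 13

Remark: atom labels C1–C10 follow the ring numbering of the target (C1=C10 with the methyl on C10, C4 carbinol, C5=C6, C7 isopropyl, C8 ester) and are also used for the acyclic compounds.
Remark: C8 of compounds 19 and 20 carries no descriptor because this centre is epimerisable next to the nitro group and becomes a carbonyl carbon in step 14.

Step 1
Reactants: 1 1-bromo-2-methylpropane; 2 1-phenyl-1H-tetrazole-5-thiol
Product: 3 5-[(2-methylpropyl)sulfanyl]-1-phenyl-1H-tetrazole
Conditions: K2CO3, KI (cat.), DMF, 60 °C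
Reagents that add atoms: none
Why: Thiolate S-alkylation (SN2) of the primary bromide, with iodide catalysis offsetting the β-branching of the isobutyl group.

Step 2
Reactants: 3 5-[(2-methylpropyl)sulfanyl]-1-phenyl-1H-tetrazole
Product: 4 5-[(2-methylpropyl)sulfonyl]-1-phenyl-1H-tetrazole
Conditions: H2O2 (30% aq.), (NH4)6Mo7O24·4H2O (cat.), EtOH, 0 °C to rt
Reagents that add atoms: hydrogen peroxide, OO
Why: Molybdate-catalysed peroxide oxidation takes the sulfide through the sulfoxide to the sulfone without touching the tetrazole, the standard entry to Julia–Kocienski reagents.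

Step 3
Reactants: 5 neryl acetate
Product: 6 (2Z,6E)-8-hydroxy-3,7-dimethylocta-2,6-dien-1-yl acetate
Conditions: SeO2 (0.3 equiv), tBuOOH (3 equiv), salicylic acid (0.1 equiv), CH2Cl2, rt
Reagents that add atoms: tert-butyl hydroperoxide, CC(C)(C)OO (terminal oxidant; the oxygen is relayed through SeO2, O=[Se]=O)
Why: Catalytic SeO2 allylic oxidation (ene reaction, then 2,3-sigmatropic shift) attacks the electron-rich terminal trisubstituted alkene at its E-methyl group, so the new CH2OH (C9) is placed E while the acetate-deactivated Z-alkene is left alone.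

Step 4
Reactants: 6 (2Z,6E)-8-hydroxy-3,7-dimethylocta-2,6-dien-1-yl acetate
Product: 7 (2Z,6E)-8-[(tert-butyldimethylsilyl)oxy]-3,7-dimethylocta-2,6-dien-1-yl acetate
Conditions: TBSCl, imidazole, DMF, 0 °C to rt
Reagents that add atoms: tert-butyldimethylsilyl chloride, CC(C)(C)[Si](C)(C)Cl
Why: Standard silylation of a primary allylic alcohol, giving a silyl ether that is orthogonal to the acetate removed next.

Step 5
Reactants: 7 (2Z,6E)-8-[(tert-butyldimethylsilyl)oxy]-3,7-dimethylocta-2,6-dien-1-yl acetate
Product: 8 (2Z,6E)-8-[(tert-butyldimethylsilyl)oxy]-3,7-dimethylocta-2,6-dien-1-ol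
Conditions: K2CO3 (cat.), MeOH, 0 °C to rt
Reagents that add atoms: none
Why: Base-catalysed transesterification (methanolysis) removes the acetate under conditions to which the silyl ether and both alkenes are inert.

Step 6
Reactants: 8 (2Z,6E)-8-[(tert-butyldimethylsilyl)oxy]-3,7-dimethylocta-2,6-dien-1-ol
Product: 9 [(2S,3R)-3-{(3E)-5-[(tert-butyldimethylsilyl)oxy]-4-methylpent-3-en-1-yl}-3-methyloxiran-2-yl]methanol
Conditions: Ti(OiPr)4 (10 mol%), L-(+)-diethyl tartrate (12 mol%), tBuOOH (in decane), 4 Å MS, CH2Cl2, −20 °C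
Reagents that add atoms: tert-butyl hydroperoxide, CC(C)(C)OO
Why: Katsuki–Sharpless asymmetric epoxidation oxidises only the allylic-alcohol alkene; the L-(+)-tartrate catalyst gives the 2S-configured carbinol-bearing carbon and the Z geometry translates into the cis (2S,3R)-epoxide, which fixes the future C5 (S) and C4 (R).

Step 7
Reactants: 9 [(2S,3R)-3-{(3E)-5-[(tert-butyldimethylsilyl)oxy]-4-methylpent-3-en-1-yl}-3-methyloxiran-2-yl]methanol
Product: 10 (2R,3R)-3-{(3E)-5-[(tert-butyldimethylsilyl)oxy]-4-methylpent-3-en-1-yl}-3-methyloxirane-2-carbaldehyde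
Conditions: Dess–Martin periodinane, NaHCO3, CH2Cl2, 0 °C
Reagents that add atoms: none
Why: Dess–Martin oxidation under bicarbonate buffer gives the epoxy aldehyde without epoxide opening, the oxirane α-hydrogen being practically non-enolisable (the descriptor at C2 changes by priority only, not in space).

Step 8
Reactants: 10 (2R,3R)-3-{(3E)-5-[(tert-butyldimethylsilyl)oxy]-4-methylpent-3-en-1-yl}-3-methyloxirane-2-carbaldehyde; 4 5-[(2-methylpropyl)sulfonyl]-1-phenyl-1H-tetrazole
Product: 11 tert-butyl(dimethyl){[(2E)-2-methyl-5-{(2R,3S)-2-methyl-3-[(1E)-3-methylbut-1-en-1-yl]oxiran-2-yl}pent-2-en-1-yl]oxy}silane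
Conditions: 4, KN(SiMe3)2, DME, −60 °C; then 10, −60 °C to rt
Reagents that add atoms: none
Why: Julia–Kocienski olefination, in which the potassium salt of the phenyltetrazolyl sulfone adds to the aldehyde through an open transition state and Smiles rearrangement–elimination gives the E-C6=C7 alkene, the epoxide centres being untouched.

Step 9
Reactants: 11 tert-butyl(dimethyl){[(2E)-2-methyl-5-{(2R,3S)-2-methyl-3-[(1E)-3-methylbut-1-en-1-yl]oxiran-2-yl}pent-2-en-1-yl]oxy}silane
Product: 12 (2E)-2-methyl-5-{(2R,3S)-2-methyl-3-[(1E)-3-methylbut-1-en-1-yl]oxiran-2-yl}pent-2-en-1-ol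
Conditions: Bu4NF, THF, 0 °C
Reagents that add atoms: none
Why: Fluoride-mediated desilylation is neutral toward the vinyl epoxide and frees the primary allylic alcohol at C9.

Step 10
Reactants: 12 (2E)-2-methyl-5-{(2R,3S)-2-methyl-3-[(1E)-3-methylbut-1-en-1-yl]oxiran-2-yl}pent-2-en-1-ol
Product: 14 (2R,3S)-2-[(3E)-5-bromo-4-methylpent-3-en-1-yl]-2-methyl-3-[(1E)-3-methylbut-1-en-1-yl]oxirane, via allylic mesylate 13 (not isolated)
Conditions: MsCl, Et3N, THF, −40 °C; then LiBr, THF, −40 to 0 °C
Reagents that add atoms: lithium bromide, [Li+].[Br-]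
Why: Mesylation followed by SN2 displacement with bromide at low temperature converts the allylic alcohol into the bromide without allylic transposition and without acid, a protocol long used for epoxide-bearing terpenoid allylic bromides.

Step 11
Reactants: 14 (2R,3S)-2-[(3E)-5-bromo-4-methylpent-3-en-1-yl]-2-methyl-3-[(1E)-3-methylbut-1-en-1-yl]oxirane; 15 ethyl nitroacetate
Product: 16 ethyl (4E)-4-methyl-7-{(2R,3S)-2-methyl-3-[(1E)-3-methylbut-1-en-1-yl]oxiran-2-yl}-2-nitrohept-4-enoate (both epimers at the nitro carbon)
Conditions: 15 (4 equiv), iPr2NEt, Bu4NI (cat.), DMF, 0 °C to rt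
Reagents that add atoms: none
Why: SN2 C-alkylation of the soft, doubly stabilised nitroacetate anion by the allylic bromide; ethyl nitroacetate serves as the nitromethane equivalent because simple nitronate salts are alkylated on oxygen by allylic halides, and its excess suppresses double alkylation.

Step 12
Reactants: 16 ethyl (4E)-4-methyl-7-{(2R,3S)-2-methyl-3-[(1E)-3-methylbut-1-en-1-yl]oxiran-2-yl}-2-nitrohept-4-enoate
Product: 18 (2R,3S)-2-methyl-2-[(3E)-4-methyl-6-nitrohex-3-en-1-yl]-3-[(1E)-3-methylbut-1-en-1-yl]oxirane, via dipotassium nitronate carboxylate 17 (not isolated)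
Conditions: KOH, EtOH–H2O, rt; then AcOH to pH 5–6, 0 °C to rt
Reagents that add atoms: none
Why: Saponification of the α-nitro ester to the carboxylate nitronate and mild acidification trigger the facile decarboxylation of the α-nitro carboxylate, leaving the primary nitroalkane (C8) with the base-stable vinyl epoxide intact.

Step 13
Reactants: 18 (2R,3S)-2-methyl-2-[(3E)-4-methyl-6-nitrohex-3-en-1-yl]-3-[(1E)-3-methylbut-1-en-1-yl]oxirane
Product: 19 (4R,7S)-8-nitrogermacra-1(10)E,5E-dien-4-ol [(1R,2E,4S,7E)-1,7-dimethyl-5-nitro-4-(propan-2-yl)cyclodeca-2,7-dien-1-ol; both epimers at the nitro carbon]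
Conditions: Pd2(dba)3·CHCl3 (5 mol%), PPh3 (40 mol%), THF, 40 °C, slow addition of 18 to 0.005 M
Reagents that add atoms: none
Why: Zerovalent palladium binds the C6=C7 alkene of 18 on the face opposite the C5–O bond and ionises the epoxide to a syn,syn-π-allyl complex (C5–C6–C7) carrying the C4 alkoxide, which deprotonates the C8 nitromethylene, so the nitronate forms when and where the electrophile exists and no external base is needed. The nitronate carbon then adds to the distal allyl terminus C7 on the face away from the metal, creating C7–C8; the closest known reaction type is the Tsuji–Trost macrocyclisation of vinyl epoxides carrying a tethered carbon pronucleophile under neutral conditions, combined with the established carbon-allylation of nitronates by π-allyl palladium species. The ten-membered ring closes in the mode in which all three allyl carbons become ring atoms, the new E-C5=C6 bond lying inside the ring, not in the eight-membered mode through C5 that would leave the alkenyl group outside the ring. C7 is controlled by the C5 configuration of the epoxide: two successive inversions (metal anti to oxygen, carbon anti to metal) amount to net retention, and because the E-C6=C7 alkene and the s-trans ionisation conformer fix a syn,syn allyl, the (4R,5S)-epoxide is relayed into 7S with an E-C5=C6 alkene while C4 keeps its oxygen and its R configuration. The step needs distal over proximal attack and carbon over oxygen alkylation: attack at C5 would confine the E-C1=C10 alkene in an eight-membered ring and must approach a carbon flanked by the quaternary C4, whereas attack at C7 gives a relaxed E,E-cyclodecadiene, and any O-allyl nitronate is re-ionised by the catalyst. High dilution with slow addition keeps the alkylation intramolecular.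

Step 14
Reactants: 19 (4R,7S)-8-nitrogermacra-1(10)E,5E-dien-4-ol
Product: 21 (4R,7S)-4-hydroxygermacra-1(10)E,5E-dien-8-one, via sodium nitronate 20 (not isolated)
Conditions: NaOMe, MeOH, 0 °C; then TiCl3 (aq.), NH4OAc, THF–H2O, pH 5–6, 0 °C to rt
Reagents that add atoms: water, O
Why: McMurry's buffered TiCl3 variant of the Nef reaction reduces the preformed nitronate to the imine, which hydrolyses at pH 5–6 to the ketone under conditions mild enough to spare the tertiary allylic alcohol and the C7 centre of the β,γ-unsaturated ketone.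

Step 15
Reactants: 21 (4R,7S)-4-hydroxygermacra-1(10)E,5E-dien-8-one
Product: 22 (4R,7S,8S)-germacra-1(10)E,5E-diene-4,8-diol
Conditions: (R)-2-methyl-CBS-oxazaborolidine [(3aR)-1-methyl-3,3-diphenyltetrahydro-1H,3H-pyrrolo[1,2-c][1,3,2]oxazaborole] (1 equiv), catecholborane, toluene, −78 °C; MeOH, then aq. NaOH work-up
Reagents that add atoms: none
Why: Corey–Bakshi–Shibata reduction, in which the (R)-oxazaborolidine binds the ketone anti to its larger α-branched flank (C7) and delivers hydride to give the 8S alcohol by reagent control, at a temperature at which enolisation toward C7 and hydroboration of the alkenes do not compete.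

Step 16
Reactants: 22 (4R,7S,8S)-germacra-1(10)E,5E-diene-4,8-diol; 23 4-acetoxybenzoyl chloride
Product: 24 (4R,7S,8S)-4-hydroxygermacra-1(10)E,5E-dien-8-yl 4-acetoxybenzoate
Conditions: 23, pyridine, DMAP (cat.), CH2Cl2, 0 °C to rt
Reagents that add atoms: none
Why: Nucleophilic-catalysed acylation with the aroyl chloride occurs only at the secondary C8 hydroxyl, with retention, the tertiary C4 hydroxyl being unreactive, and the phenol is carried as its acetate to prevent self-acylation of the reagent.

Step 17
Reactants: 24 (4R,7S,8S)-4-hydroxygermacra-1(10)E,5E-dien-8-yl 4-acetoxybenzoate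
Product: 25 (4R,7S,8S)-4-hydroxygermacra-1(10)E,5E-dien-8-yl 4-hydroxybenzoate (target)
Conditions: NH4OAc, MeOH–H2O, rt
Reagents that add atoms: none
Why: Chemoselective solvolysis of the aryl acetate, whose phenoxide leaving group makes it far more labile than the hindered secondary alkyl benzoate, unmasks the phenol under neutral conditions.

Compound list
1 | 1-bromo-2-methylpropane | CC(C)CBr | starting material
2 | 1-phenyl-1H-tetrazole-5-thiol | Sc1nnnn1-c1ccccc1 | starting material
3 | 5-[(2-methylpropyl)sulfanyl]-1-phenyl-1H-tetrazole | CC(C)CSc1nnnn1-c1ccccc1 | intermediate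
4 | 5-[(2-methylpropyl)sulfonyl]-1-phenyl-1H-tetrazole | CC(C)CS(=O)(=O)c1nnnn1-c1ccccc1 | intermediate
5 | neryl acetate | CC(C)=CCC/C(C)=C\COC(C)=O | starting material
6 | (2Z,6E)-8-hydroxy-3,7-dimethylocta-2,6-dien-1-yl acetate | OC/C(C)=C/CC/C(C)=C\COC(C)=O | intermediate
7 | (2Z,6E)-8-[(tert-butyldimethylsilyl)oxy]-3,7-dimethylocta-2,6-dien-1-yl acetate | CC(C)(C)[Si](C)(C)OC/C(C)=C/CC/C(C)=C\COC(C)=O | intermediate
8 | (2Z,6E)-8-[(tert-butyldimethylsilyl)oxy]-3,7-dimethylocta-2,6-dien-1-ol | CC(C)(C)[Si](C)(C)OC/C(C)=C/CC/C(C)=C\CO | intermediate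
9 | [(2S,3R)-3-{(3E)-5-[(tert-butyldimethylsilyl)oxy]-4-methylpent-3-en-1-yl}-3-methyloxiran-2-yl]methanol | CC(C)(C)[Si](C)(C)OC/C(C)=C/CC[C@@]1(C)O[C@H]1CO | intermediate
10 | (2R,3R)-3-{(3E)-5-[(tert-butyldimethylsilyl)oxy]-4-methylpent-3-en-1-yl}-3-methyloxirane-2-carbaldehyde | CC(C)(C)[Si](C)(C)OC/C(C)=C/CC[C@@]1(C)O[C@H]1C=O | intermediate
11 | tert-butyl(dimethyl){[(2E)-2-methyl-5-{(2R,3S)-2-methyl-3-[(1E)-3-methylbut-1-en-1-yl]oxiran-2-yl}pent-2-en-1-yl]oxy}silane | CC(C)(C)[Si](C)(C)OC/C(C)=C/CC[C@@]1(C)O[C@H]1/C=C/C(C)C | intermediate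
12 | (2E)-2-methyl-5-{(2R,3S)-2-methyl-3-[(1E)-3-methylbut-1-en-1-yl]oxiran-2-yl}pent-2-en-1-ol | OC/C(C)=C/CC[C@@]1(C)O[C@H]1/C=C/C(C)C | intermediate
13 | methanesulfonate of 12 (allylic mesylate, not isolated) | CS(=O)(=O)OC/C(C)=C/CC[C@@]1(C)O[C@H]1/C=C/C(C)C | intermediate
14 | (2R,3S)-2-[(3E)-5-bromo-4-methylpent-3-en-1-yl]-2-methyl-3-[(1E)-3-methylbut-1-en-1-yl]oxirane | BrC/C(C)=C/CC[C@@]1(C)O[C@H]1/C=C/C(C)C | intermediate
15 | ethyl nitroacetate | CCOC(=O)C[N+](=O)[O-] | starting material
16 | ethyl (4E)-4-methyl-7-{(2R,3S)-2-methyl-3-[(1E)-3-methylbut-1-en-1-yl]oxiran-2-yl}-2-nitrohept-4-enoate (both epimers at the nitro carbon) | CCOC(=O)C([N+](=O)[O-])C/C(C)=C/CC[C@@]1(C)O[C@H]1/C=C/C(C)C | intermediate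
17 | dipotassium nitronate carboxylate from saponification of 16 (not isolated) | [K+].[K+].[O-]C(=O)C(=[N+]([O-])[O-])C/C(C)=C/CC[C@@]1(C)O[C@H]1/C=C/C(C)C | intermediate
18 | (2R,3S)-2-methyl-2-[(3E)-4-methyl-6-nitrohex-3-en-1-yl]-3-[(1E)-3-methylbut-1-en-1-yl]oxirane (nitro vinyl epoxide, the (4R,5S)-cis-epoxide) | [O-][N+](=O)CC/C(C)=C/CC[C@@]1(C)O[C@H]1/C=C/C(C)C | intermediate
19 | (4R,7S)-8-nitrogermacra-1(10)E,5E-dien-4-ol (both epimers at C8) | C/C1=C\CC[C@@](C)(O)/C=C/[C@H](C(C)C)C([N+](=O)[O-])C1 | intermediate
20 | sodium nitronate of 19 (not isolated) | [Na+].C/C1=C\CC[C@@](C)(O)/C=C/[C@H](C(C)C)C(=[N+]([O-])[O-])C1 | intermediate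
21 | (4R,7S)-4-hydroxygermacra-1(10)E,5E-dien-8-one | C/C1=C\CC[C@@](C)(O)/C=C/[C@H](C(C)C)C(=O)C1 | intermediate
22 | (4R,7S,8S)-germacra-1(10)E,5E-diene-4,8-diol | C/C1=C\CC[C@@](C)(O)/C=C/[C@H](C(C)C)[C@@H](O)C1 | intermediate
23 | 4-acetoxybenzoyl chloride | CC(=O)Oc1ccc(cc1)C(Cl)=O | starting material
24 | (4R,7S,8S)-4-hydroxygermacra-1(10)E,5E-dien-8-yl 4-acetoxybenzoate | C/C1=C\CC[C@@](C)(O)/C=C/[C@H](C(C)C)[C@@H](OC(=O)c2ccc(OC(C)=O)cc2)C1 | intermediate
25 | (4R,7S,8S)-4-hydroxygermacra-1(10)E,5E-dien-8-yl 4-hydroxybenzoate | C/C1=C\CC[C@@](C)(O)/C=C/[C@H](C(C)C)[C@@H](OC(=O)c2ccc(O)cc2)C1 | target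

Total step count: 17. Longest linear sequence: 15 steps (steps 3 to 17, from neryl acetate); steps 1 and 2 form the two-step sulfone branch.

Steps most likely to fail

Step 13. Ring closure at the hindered C7 terminus may be outrun by β-hydride loss from the π-allyl complex (giving an acyclic dienol), by attack at C5, or by intermolecular alkylation. The fallback reverses the order in which the two bonds to C8 are made and closes the ring at the unhindered primary terminus C9. It sets out from 11. Pd(PPh3)4 in THF with a large excess of nitromethane should open the vinyl epoxide intermolecularly in the same 1,4 sense and with the same net retention, giving (2E,6R,7E,9S)-1-[(tert-butyldimethylsilyl)oxy]-2,6,10-trimethyl-9-(nitromethyl)undeca-2,7-dien-6-ol F1. Bu4NF buffered with AcOH would then give (2E,6R,7E,9S)-2,6,10-trimethyl-9-(nitromethyl)undeca-2,7-diene-1,6-diol F2, and ClCO2Me with pyridine at −20 °C should acylate only the primary allylic hydroxyl to give (2E,6R,7E,9S)-6-hydroxy-2,6,10-trimethyl-9-(nitromethyl)undeca-2,7-dien-1-yl methyl carbonate F3. With Pd2(dba)3·CHCl3 and PPh3 in THF at high dilution, zerovalent palladium ionises the carbonate, the released methoxide forms the nitronate, and C8 attacks C9; this forms the C8–C9 bond and returns to the route at 19.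

Step 14. Once C8 is a carbonyl, the C5=C6 alkene may drift into conjugation, C7 may lose its configuration by enolisation, or the tertiary allylic alcohol may enter an acid-promoted transannular cyclisation during the aqueous titanium stage. The fallback avoids the nitronate and the aqueous titanium medium by passing through an isolable oxime. It sets out from 19. SnCl2, PhSH and Et3N in MeCN at rt (stannous thiolate reduction of a secondary nitro group) should stop at (4R,7S)-4-hydroxygermacra-1(10)E,5E-dien-8-one oxime F4. Dess–Martin periodinane in wet CH2Cl2 with NaHCO3 at 0 °C then cleaves the oxime under neutral conditions and returns to the route at 21, which is taken directly into step 15.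

Step 15. Hydride delivery may show poor facial selectivity if the conformational bias of the ten-membered ring opposes the catalyst. The fallback accepts the ring's preferred face and corrects C8 by inversion during esterification. It sets out from 21. (S)-2-Methyl-CBS-oxazaborolidine with catecholborane at −78 °C, now matched with the substrate bias, should give (4R,7S,8R)-germacra-1(10)E,5E-diene-4,8-diol F5. Mitsunobu esterification of F5 (PPh3, diisopropyl azodicarboxylate, 4-acetoxybenzoic acid, toluene, 0 °C) inverts C8, leaves the tertiary C4 hydroxyl untouched, and returns to the route at 24, so that step 16 is skipped.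

Further compounds
F1 | step 13 | (2E,6R,7E,9S)-1-[(tert-butyldimethylsilyl)oxy]-2,6,10-trimethyl-9-(nitromethyl)undeca-2,7-dien-6-ol | CC(C)(C)[Si](C)(C)OC/C(C)=C/CC[C@@](C)(O)/C=C/[C@@H](C[N+](=O)[O-])C(C)C
F2 | step 13 | (2E,6R,7E,9S)-2,6,10-trimethyl-9-(nitromethyl)undeca-2,7-diene-1,6-diol | OC/C(C)=C/CC[C@@](C)(O)/C=C/[C@@H](C[N+](=O)[O-])C(C)C
F3 | step 13 | (2E,6R,7E,9S)-6-hydroxy-2,6,10-trimethyl-9-(nitromethyl)undeca-2,7-dien-1-yl methyl carbonate | COC(=O)OC/C(C)=C/CC[C@@](C)(O)/C=C/[C@@H](C[N+](=O)[O-])C(C)C
F4 | step 14 | (4R,7S)-4-hydroxygermacra-1(10)E,5E-dien-8-one oxime | C/C1=C\CC[C@@](C)(O)/C=C/[C@H](C(C)C)C(=NO)C1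
F5 | step 15 | (4R,7S,8R)-germacra-1(10)E,5E-diene-4,8-diol | C/C1=C\CC[C@@](C)(O)/C=C/[C@H](C(C)C)[C@H](O)C1
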